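**Retrosynthetic overview**
- The C3–benzyl bond is made late, by alkylating the enediolate of an α‑hydroxy‑γ‑lactone with a vanillyl bromide on the face away from the C4 side chain; O‑debenzylation ends the route.
- The α‑hydroxy lactone comes from a hydroxymalonate lactone (saponification, decarboxylation). That lactone comes from SN2 acetolysis of a donor–acceptor cyclopropane, with inversion at the benzylic carbon, and oxidation of the enolate set free.
- The cyclopropane–lactone bicycle comes from an (E)‑cinnamaldehyde and bromomalonate in one flask: organocatalytic Michael addition/alkylation, then borohydride reduction and lactonization.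
- Ring order: cyclopropane first, γ‑lactone second, both in the same operation. The cyclopropane is opened in the next step; the lactone is the ring of the target (it is opened and re‑closed once, in the decarboxylation step).
- Both aryl units come from O‑benzylvanillin stock (aldehyde for the enal, alcohol for the bromide).

Assumption: compounds 1, 2, 4 and 12, the prolinol silyl ether catalyst and common reagents are bought; a sequence run in one flask without isolation counts as one step.

**Step 1**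
Reactants: 1 4-(benzyloxy)-3-methoxybenzaldehyde; 2 (triphenylphosphoranylidene)acetaldehyde
Product: 3 (2E)-3-[4-(benzyloxy)-3-methoxyphenyl]prop-2-enal
Conditions: toluene, 80 °C
Reagents that add atoms: none
Why: Wittig olefination with a stabilized ylide gives the (E)-enal under thermodynamic control; no stereocentre is formed.

**Step 2**
Reactants: 3 (2E)-3-[4-(benzyloxy)-3-methoxyphenyl]prop-2-enal; 4 dimethyl 2-bromomalonate
Product: 7 methyl (1S,5R,6S)-6-[4-(benzyloxy)-3-methoxyphenyl]-2-oxo-3-oxabicyclo[3.1.0]hexane-1-carboxylate, via formylcyclopropane diester 5 (not isolated), via hydroxymethylcyclopropane diester 6 (not isolated)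
Conditions: (S)-α,α-diphenylprolinol trimethylsilyl ether (10 mol%), 2,6-lutidine (1.1 equiv), CH2Cl2, 0 °C; then MeOH, NaBH4, 0 °C; aq. NH4Cl
Reagents that add atoms: none
Why: Iminium–enamine Michael-initiated ring closure: the bromomalonate adds to the iminium ion on the face away from the CPh2OSiMe3 group and the enamine then displaces bromide, setting both carbons of the trans-cyclopropane under catalyst control; borohydride reduction gives a CH2OH that is cis to one ester and lactonizes, so cyclopropane and lactone form in the same flask.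

**Step 3**
Reactants: 7 methyl (1S,5R,6S)-6-[4-(benzyloxy)-3-methoxyphenyl]-2-oxo-3-oxabicyclo[3.1.0]hexane-1-carboxylate
Product: 9 methyl (4R)-4-{(R)-(acetyloxy)[4-(benzyloxy)-3-methoxyphenyl]methyl}-3-hydroxy-2-oxooxolane-3-carboxylate (both C3 epimers), via cesium enolate 8 (not isolated)
Conditions: CsOAc (2 equiv), DMSO, 50 °C; then 3-phenyl-2-(phenylsulfonyl)oxaziridine, 20 °C; cold 1 M HCl
Reagents that add atoms: cesium acetate CC(=O)[O-].[Cs+]; 3-phenyl-2-(phenylsulfonyl)oxaziridine O=S(=O)(c1ccccc1)N1OC1c1ccccc1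
Why: Proposed new method: acetate opens the doubly activated donor–acceptor cyclopropane by SN2 attack at the aryl-bearing carbon with inversion, which sets the carbinol carbon as R (closest known type: stereospecific azide and amine openings of 2-arylcyclopropane-1,1-diesters), and the stabilized enolate released is hydroxylated in the same flask by Davis oxidation, the C3 configuration being irrelevant because it is erased in step 6.

**Step 4**
Reactants: 9 methyl (4R)-4-{(R)-(acetyloxy)[4-(benzyloxy)-3-methoxyphenyl]methyl}-3-hydroxy-2-oxooxolane-3-carboxylate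
Product: 11 (4R)-4-{(R)-[4-(benzyloxy)-3-methoxyphenyl](hydroxy)methyl}-3-hydroxyoxolan-2-one (both C3 epimers), via hydroxymalonic acid 10 (not isolated)
Conditions: LiOH, THF/H2O, 20 °C; 1 M HCl to pH 2, 0 °C; then pyridine (cat.), toluene, 90 °C
Reagents that add atoms: lithium hydroxide [Li+].[OH-] (its oxygen enters the carboxyl groups; one may remain in the lactone carbonyl)
Why: Saponification of acetate, methyl ester and lactone, then malonic-type decarboxylation of the hydroxymalonic acid and re-lactonization through the primary hydroxyl (the more stable γ-lactone); C4 and the carbinol carbon are not touched.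

**Step 5**
Reactants: 12 [4-(benzyloxy)-3-methoxyphenyl]methanol
Product: 13 1-(benzyloxy)-4-(bromomethyl)-2-methoxybenzene
Conditions: PBr3, Et2O, 0 °C
Reagents that add atoms: phosphorus tribromide BrP(Br)Br
Why: SN2 bromination of a benzylic alcohol through its phosphite ester; the bromide is used fresh.

**Step 6**
Reactants: 11 (4R)-4-{(R)-[4-(benzyloxy)-3-methoxyphenyl](hydroxy)methyl}-3-hydroxyoxolan-2-one; 13 1-(benzyloxy)-4-(bromomethyl)-2-methoxybenzene
Product: 15 (3S,4R)-3-[4-(benzyloxy)-3-methoxybenzyl]-4-{(R)-[4-(benzyloxy)-3-methoxyphenyl](hydroxy)methyl}-3-hydroxyoxolan-2-one, via trilithium enediolate 14 (not isolated)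
Conditions: LiN(iPr)2 (3.3 equiv), THF/DMPU, −78 °C; then 13, −78 to −40 °C; AcOH
Reagents that add atoms: none
Why: Fráter–Seebach-type C-alkylation of the α-hydroxy lactone enediolate (as used for trachelogenin-type lignans): the bromide enters anti to the C4 substituent, so the benzyl group ends trans and the tertiary hydroxyl cis to the side chain, giving 3S from either C3 epimer of 11.

**Step 7**
Reactants: 15 (3S,4R)-3-[4-(benzyloxy)-3-methoxybenzyl]-4-{(R)-[4-(benzyloxy)-3-methoxyphenyl](hydroxy)methyl}-3-hydroxyoxolan-2-one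
Product: 16 (3S,4R)-3-hydroxy-3-(4-hydroxy-3-methoxybenzyl)-4-[(R)-hydroxy(4-hydroxy-3-methoxyphenyl)methyl]oxolan-2-one
Conditions: H2 (1 atm), Pd/C (10%), EtOAc, 20 °C, stopped at 2 equiv H2
Reagents that add atoms: none
Why: Hydrogenolysis of the two aryl benzyl ethers under neutral conditions, where the secondary benzylic alcohol (which needs acid or forcing conditions to be cleaved) and the lactone survive, as in debenzylation of phenolic lignin model carbinols; no stereocentre is touched.

**Compound list**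
1 | 4-(benzyloxy)-3-methoxybenzaldehyde | COc1cc(C=O)ccc1OCc1ccccc1 | starting material
2 | (triphenylphosphoranylidene)acetaldehyde | O=CC=P(c1ccccc1)(c1ccccc1)c1ccccc1 | starting material
3 | (2E)-3-[4-(benzyloxy)-3-methoxyphenyl]prop-2-enal | COc1cc(/C=C/C=O)ccc1OCc1ccccc1 | intermediate
4 | dimethyl 2-bromomalonate | COC(=O)C(Br)C(=O)OC | starting material
5 | dimethyl (2S,3R)-2-[4-(benzyloxy)-3-methoxyphenyl]-3-formylcyclopropane-1,1-dicarboxylate | COC(=O)C1(C(=O)OC)[C@H](c2ccc(OCc3ccccc3)c(OC)c2)[C@H]1C=O | intermediate (not isolated)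
6 | dimethyl (2S,3R)-2-[4-(benzyloxy)-3-methoxyphenyl]-3-(hydroxymethyl)cyclopropane-1,1-dicarboxylate | COC(=O)C1(C(=O)OC)[C@H](c2ccc(OCc3ccccc3)c(OC)c2)[C@H]1CO | intermediate (not isolated)
7 | methyl (1S,5R,6S)-6-[4-(benzyloxy)-3-methoxyphenyl]-2-oxo-3-oxabicyclo[3.1.0]hexane-1-carboxylate | COC(=O)[C@]12[C@H](c3ccc(OCc4ccccc4)c(OC)c3)[C@H]1COC2=O | intermediate
8 | cesium enolate of methyl (4R)-4-{(R)-(acetyloxy)[4-(benzyloxy)-3-methoxyphenyl]methyl}-2-oxooxolane-3-carboxylate | [Cs+].COC(=O)C1=C([O-])OC[C@@H]1[C@@H](OC(C)=O)c1ccc(OCc2ccccc2)c(OC)c1 | intermediate (not isolated)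
9 | methyl (4R)-4-{(R)-(acetyloxy)[4-(benzyloxy)-3-methoxyphenyl]methyl}-3-hydroxy-2-oxooxolane-3-carboxylate, C3 epimer mixture | COC(=O)C1(O)C(=O)OC[C@@H]1[C@@H](OC(C)=O)c1ccc(OCc2ccccc2)c(OC)c1 | intermediate
10 | 2-{(1R,2R)-1-[4-(benzyloxy)-3-methoxyphenyl]-1,3-dihydroxypropan-2-yl}-2-hydroxypropanedioic acid | OC(=O)C(O)(C(=O)O)[C@H](CO)[C@@H](O)c1ccc(OCc2ccccc2)c(OC)c1 | intermediate (not isolated)
11 | (4R)-4-{(R)-[4-(benzyloxy)-3-methoxyphenyl](hydroxy)methyl}-3-hydroxyoxolan-2-one, C3 epimer mixture | OC1C(=O)OC[C@@H]1[C@@H](O)c1ccc(OCc2ccccc2)c(OC)c1 | intermediate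
12 | [4-(benzyloxy)-3-methoxyphenyl]methanol | COc1cc(CO)ccc1OCc1ccccc1 | starting material
13 | 1-(benzyloxy)-4-(bromomethyl)-2-methoxybenzene | COc1cc(CBr)ccc1OCc1ccccc1 | intermediate
14 | trilithium enediolate/alkoxide of 11 | [Li+].[Li+].[Li+].[O-]C1=C([O-])OC[C@@H]1[C@@H]([O-])c1ccc(OCc2ccccc2)c(OC)c1 | intermediate (not isolated)
15 | (3S,4R)-3-[4-(benzyloxy)-3-methoxybenzyl]-4-{(R)-[4-(benzyloxy)-3-methoxyphenyl](hydroxy)methyl}-3-hydroxyoxolan-2-one | COc1cc(C[C@@]2(O)C(=O)OC[C@@H]2[C@@H](O)c2ccc(OCc3ccccc3)c(OC)c2)ccc1OCc1ccccc1 | intermediate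
16 | (3S,4R)-3-hydroxy-3-(4-hydroxy-3-methoxybenzyl)-4-[(R)-hydroxy(4-hydroxy-3-methoxyphenyl)methyl]oxolan-2-one | COc1cc(C[C@@]2(O)C(=O)OC[C@@H]2[C@@H](O)c2ccc(O)c(OC)c2)ccc1O | target

**Step count:** 7 steps in total. The longest linear sequence is 6 steps (1, 2, 3, 4, 6, 7); step 5 makes the bromide 13.

**Steps most likely to fail**

1. Step 3. The acetate may open the electron-rich cyclopropane partly through a benzylic cation, eroding the carbinol configuration, and the one-flask enolate oxidation may be incomplete. The fallback sets out from 1 and comes back at 11, and makes the C–C bond next to the carbinol by an enamine aldol instead of opening a ring. L-Proline-catalysed cross-aldol of 1 with methyl 4-oxobutanoate (slow addition, DMF, 4 °C) gives the anti-aldol methyl (3S,4R)-4-[4-(benzyloxy)-3-methoxyphenyl]-3-formyl-4-hydroxybutanoate F1. NaBH4 in MeOH and a trace of acid then give (4R)-4-{(R)-[4-(benzyloxy)-3-methoxyphenyl](hydroxy)methyl}oxolan-2-one F2. Its dianion (LiN(iPr)2, 2.2 equiv, THF, −78 °C) is hydroxylated with 3-phenyl-2-(phenylsulfonyl)oxaziridine to give 11.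

2. Step 6. The trianion may be poorly soluble, or may be O-benzylated at the secondary alkoxide. The fallback sets out from 11 and comes back at 15, and alkylates a protected mono-anion instead. Et3SiCl and imidazole in DMF give (4R)-4-{(R)-[4-(benzyloxy)-3-methoxyphenyl][(triethylsilyl)oxy]methyl}-3-[(triethylsilyl)oxy]oxolan-2-one F3. LiN(iPr)2 (1.1 equiv) and 13 at −78 °C give, again anti to the C4 substituent, (3S,4R)-3-[4-(benzyloxy)-3-methoxybenzyl]-4-{(R)-[4-(benzyloxy)-3-methoxyphenyl][(triethylsilyl)oxy]methyl}-3-[(triethylsilyl)oxy]oxolan-2-one F4. HF·pyridine in THF then gives 15.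

3. Step 7. Once the phenol is free, the p-hydroxybenzylic C–O bond may be hydrogenolysed too. The fallback sets out from 15 and comes back at 16, and removes the carbinol before hydrogenolysis. Dess–Martin periodinane oxidizes the secondary alcohol to (3S,4S)-3-[4-(benzyloxy)-3-methoxybenzyl]-4-[4-(benzyloxy)-3-methoxybenzoyl]-3-hydroxyoxolan-2-one F5. H2 over Pd/C in EtOAc then cleaves the benzyl ethers to (3S,4S)-3-hydroxy-4-(4-hydroxy-3-methoxybenzoyl)-3-(4-hydroxy-3-methoxybenzyl)oxolan-2-one F6. Catalyst-controlled transfer hydrogenation with RuCl(p-cymene)[(R,R)-TsDPEN] in HCO2H/Et3N restores the (R)-carbinol and gives 16.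

**Further compounds**
F1 | step 3 | methyl (3S,4R)-4-[4-(benzyloxy)-3-methoxyphenyl]-3-formyl-4-hydroxybutanoate | COC(=O)C[C@H](C=O)[C@@H](O)c1ccc(OCc2ccccc2)c(OC)c1
F2 | step 3 | (4R)-4-{(R)-[4-(benzyloxy)-3-methoxyphenyl](hydroxy)methyl}oxolan-2-one | O=C1OC[C@@H](C1)[C@@H](O)c1ccc(OCc2ccccc2)c(OC)c1
F3 | step 6 | (4R)-4-{(R)-[4-(benzyloxy)-3-methoxyphenyl][(triethylsilyl)oxy]methyl}-3-[(triethylsilyl)oxy]oxolan-2-one | CC[Si](CC)(CC)OC1C(=O)OC[C@@H]1[C@@H](O[Si](CC)(CC)CC)c1ccc(OCc2ccccc2)c(OC)c1
F4 | step 6 | (3S,4R)-3-[4-(benzyloxy)-3-methoxybenzyl]-4-{(R)-[4-(benzyloxy)-3-methoxyphenyl][(triethylsilyl)oxy]methyl}-3-[(triethylsilyl)oxy]oxolan-2-one | COc1cc(C[C@@]2(O[Si](CC)(CC)CC)C(=O)OC[C@@H]2[C@@H](O[Si](CC)(CC)CC)c2ccc(OCc3ccccc3)c(OC)c2)ccc1OCc1ccccc1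
F5 | step 7 | (3S,4S)-3-[4-(benzyloxy)-3-methoxybenzyl]-4-[4-(benzyloxy)-3-methoxybenzoyl]-3-hydroxyoxolan-2-one | COc1cc(C[C@@]2(O)C(=O)OC[C@@H]2C(=O)c2ccc(OCc3ccccc3)c(OC)c2)ccc1OCc1ccccc1
F6 | step 7 | (3S,4S)-3-hydroxy-4-(4-hydroxy-3-methoxybenzoyl)-3-(4-hydroxy-3-methoxybenzyl)oxolan-2-one | COc1cc(C[C@@]2(O)C(=O)OC[C@@H]2C(=O)c2ccc(O)c(OC)c2)ccc1O
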